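**Plan**
Feature used: ring A has oxygens on C5 and C8 in a para relationship, a methoxy on C7 and its only hydrogen on C6. C5–C6–C7–C8 therefore map one-to-one onto the four carbons of a 4-hydroxy-3-methoxycyclobut-2-enone, and C4a/C8a are the C5=C6 double bond of a 4-pyranone (ring C).
Retrosynthesis: cut the O-methyl bonds at C5 and C8, then C5–C4a (electrocyclic ring expansion), then C8–C8a (pyranonyl-magnesium addition to methyl semisquarate), and last the pyranone at O1–C8a and C2–C3 (enolate aroylation, oxa-cyclisation).
Forward: ring B comes in with the aroyl chloride, ring C (the pyranone) is built onto it, the four-membered ring is attached at pyranone C6 and expanded to ring A, and two methylations finish.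
Stereochemistry: the target has no stereocentre; the carbinol centre of the cyclobutenone is racemic and disappears on aromatisation.

Key step: step 5

Assumption: the four starting materials are taken as commercial, and the cyclobutenone carbinol is carried as a racemate because the target is achiral.

Step 1
Reactants: 1 N,2-dimethoxy-N-methylacetamide; 2 ethynylmagnesium bromide
Product: 4 (E)-4-(dimethylamino)-1-methoxybut-3-en-2-one, via 1-methoxybut-3-yn-2-one 3 (not isolated)
Conditions: 2 (1.2 equiv), THF, 0 °C; cold 1 M HCl quench, Et2O extraction; Me2NH (2 M in THF) added to the dried extract, 0 °C → rt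
Reagents that add atoms: dimethylamine, CNC
Why: A Weinreb ketone synthesis stops at the ketone because the chelated tetrahedral magnesium adduct collapses only on the acidic quench, and the terminal ynone is a strong Michael acceptor that should take up dimethylamine (aza-Michael addition) to give the conjugated E-enaminone.

Step 2
Reactants: 4 (E)-4-(dimethylamino)-1-methoxybut-3-en-2-one; 5 2-methoxybenzoyl chloride
Product: 7 3-methoxy-2-(2-methoxyphenyl)-4H-pyran-4-one, via diketo enaminone 6 (not isolated)
Conditions: LiN(SiMe3)2 (2.2 equiv), THF, −78 °C; 5 (1.0 equiv), −78 → 0 °C; then CF3CO2H (excess), 0 → 40 °C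
Reagents that add atoms: none
Why: The only enolisable position of the vinylogous amide, the methoxy-bearing α'-carbon, is deprotonated and C-acylated by the aroyl chloride (Claisen-type enolate acylation, the second equivalent of base taking up the more acidic diketone), and acid then drives 6-endo addition–elimination of the aroyl enol oxygen at the enaminone β-carbon with loss of dimethylamine, the established enolate-acylation route from β-amino or β-alkoxy enones to 4-pyranones; the transient stereocentre of 6 is lost in the pyranone.

Step 3
Reactants: 8 dimethyl squarate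
Product: 10 3-methoxycyclobut-3-ene-1,2-dione, via hydroxycyclobutenone 9 (not isolated)
Conditions: LiAlH(OtBu)3 (1.05 equiv), THF, −78 → −20 °C; then 6 M HCl, CH2Cl2, rt; used promptly
Reagents that add atoms: none
Why: The hindered hydride reduces one carbonyl of the squarate by 1,2-addition and stops there, and acid-induced loss of methanol from the hydroxy enol ether (ionisation of the carbinol, hydrolysis of the oxocarbenium ion) gives the alkyl semisquarate, a known two-stage squarate-to-semisquarate conversion.

Step 4
Reactants: 7 3-methoxy-2-(2-methoxyphenyl)-4H-pyran-4-one; 10 3-methoxycyclobut-3-ene-1,2-dione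
Product: 12 4-hydroxy-3-methoxy-4-[5-methoxy-6-(2-methoxyphenyl)-4-oxo-4H-pyran-2-yl]cyclobut-2-en-1-one (racemic), via pyranonylmagnesium chloride 11 (not isolated)
Conditions: 7 added to TMPMgCl·LiCl (1.1 equiv), THF, −40 °C; then 10 (1.2 equiv), −78 °C; sat. aq. NH4Cl, −78 °C → rt
Reagents that add atoms: none
Why: Deprotonative magnesiation with the hindered amide base should remove the most acidic ring hydrogen, C6–H next to the ring oxygen (the site metalated by TMP amides in 4-pyranones and chromones), giving a vinylmagnesium species without a β-leaving group, which should add 1,2 to the ketone-like carbonyl C2 of the semisquarate, next to the methoxy-bearing carbon, in preference to the vinylogous ester carbonyl C1, as organometallic additions to alkoxycyclobutenediones do; the carbinol centre forms as a racemate and is destroyed in step 5.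

Step 5
Reactants: 12 4-hydroxy-3-methoxy-4-[5-methoxy-6-(2-methoxyphenyl)-4-oxo-4H-pyran-2-yl]cyclobut-2-en-1-one (racemic)
Product: 15 5,8-dihydroxy-3,7-dimethoxy-2-(2-methoxyphenyl)-4H-chromen-4-one, via dienylketene 13 (not isolated), via cyclohexadienone 14 (not isolated)
Conditions: degassed p-xylene (0.02 M), reflux (138 °C), argon
Reagents that add atoms: none
Why: Heating should open the C1–C4 bond of the cyclobutenone in a thermal four-electron conrotatory process to hydroxy dienylketene 13, and a six-electron disrotatory electrocyclisation then joins the ketene carbon to the pyranone C5–H carbon to give cyclohexadienone 14, whose 4a-hydrogen sits between two carbonyls and enolises at once to hydroquinone 15. The closest known reaction type is the thermal ring expansion of 4-aryl-, 4-heteroaryl- and 4-alkenyl-4-hydroxycyclobutenones to hydroquinones, with the C5=C6 bond of the quasi-aromatic pyranone serving as the two-electron component. Ring A closes as a six-membered carbocycle by 6π-electrocyclic closure (new bond C5–C4a, chromone numbering); in the product the former ketene carbon is C5, its CH neighbour C6, the methoxy-bearing carbon C7 and the former carbinol carbon C8. No stereocentre is created, since the racemic carbinol centre of 12 and the transient 4a centre of 14 both vanish on aromatisation. The step needs torquoselectivity and regioselectivity: the hydroxyl, as the donor substituent, turns outward during ring opening so that the pyranone ends up on the same side as the ketene, and closure can reach only C5 because the other neighbour of the attachment carbon is the ring oxygen. Oxygen-free solvent keeps the electron-rich hydroquinone from going on to the quinone.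

Step 6
Reactants: 15 5,8-dihydroxy-3,7-dimethoxy-2-(2-methoxyphenyl)-4H-chromen-4-one
Product: 16 3,5,7,8-tetramethoxy-2-(2-methoxyphenyl)-4H-chromen-4-one
Conditions: Me2SO4 (excess), K2CO3, acetone, reflux, argon
Reagents that add atoms: dimethyl sulfate, COS(=O)(=O)OC
Why: Williamson-type O-methylation (phenoxide alkylation) caps both phenols, the C8 hydroxyl quickly and the C5 hydroxyl, which is hydrogen-bonded to the C4 carbonyl, only with excess reagent and long reflux, while exclusion of air keeps the hydroquinone dianion from oxidising.

**Compound list**
1 | N,2-dimethoxy-N-methylacetamide | COCC(=O)N(C)OC | starting material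
2 | ethynylmagnesium bromide | C#C[Mg]Br | starting material
3 | 1-methoxybut-3-yn-2-one | COCC(=O)C#C | intermediate
4 | (E)-4-(dimethylamino)-1-methoxybut-3-en-2-one | COCC(=O)/C=C/N(C)C | intermediate
5 | 2-methoxybenzoyl chloride | COc1ccccc1C(Cl)=O | starting material
6 | (E)-5-(dimethylamino)-2-methoxy-1-(2-methoxyphenyl)pent-4-ene-1,3-dione (racemic, keto form drawn) | COc1ccccc1C(=O)C(OC)C(=O)/C=C/N(C)C | intermediate
7 | 3-methoxy-2-(2-methoxyphenyl)-4H-pyran-4-one | COc1ccccc1-c1occc(=O)c1OC | intermediate
8 | dimethyl squarate (3,4-dimethoxycyclobut-3-ene-1,2-dione) | COC1=C(OC)C(=O)C1=O | starting material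
9 | 4-hydroxy-2,3-dimethoxycyclobut-2-en-1-one (racemic) | COC1=C(OC)C(O)C1=O | intermediate
10 | 3-methoxycyclobut-3-ene-1,2-dione (methyl semisquarate) | COC1=CC(=O)C1=O | intermediate
11 | chloro[5-methoxy-6-(2-methoxyphenyl)-4-oxo-4H-pyran-2-yl]magnesium (LiCl complex) | COc1ccccc1-c1oc([Mg]Cl)cc(=O)c1OC | intermediate
12 | 4-hydroxy-3-methoxy-4-[5-methoxy-6-(2-methoxyphenyl)-4-oxo-4H-pyran-2-yl]cyclobut-2-en-1-one (racemic) | COc1ccccc1-c1oc(C2(O)C(OC)=CC2=O)cc(=O)c1OC | intermediate
13 | (3Z)-4-hydroxy-3-methoxy-4-[5-methoxy-6-(2-methoxyphenyl)-4-oxo-4H-pyran-2-yl]buta-1,3-dien-1-one (dienylketene) | O=C=C/C(OC)=C(O)\c1cc(=O)c(OC)c(-c2ccccc2OC)o1 | intermediate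
14 | 8-hydroxy-3,7-dimethoxy-2-(2-methoxyphenyl)-4H-chromene-4,5(4aH)-dione (racemic) | COc1ccccc1C1=C(OC)C(=O)C2C(=O)C=C(OC)C(O)=C2O1 | intermediate
15 | 5,8-dihydroxy-3,7-dimethoxy-2-(2-methoxyphenyl)-4H-chromen-4-one | COc1ccccc1-c1oc2c(O)c(OC)cc(O)c2c(=O)c1OC | intermediate
16 | 3,5,7,8-tetramethoxy-2-(2-methoxyphenyl)-4H-chromen-4-one | COc1ccccc1-c1oc2c(OC)c(OC)cc(OC)c2c(=O)c1OC | target

**Count**
Total steps: 6. Longest linear sequence: 5 steps (steps 1, 2, 4, 5, 6); step 3 is a one-step side branch.

**Steps most likely to fail**

Step 5 (ring expansion). The dienylketene may close too slowly onto the electron-poor pyranone double bond and be captured instead by its own hydroxyl after inward rotation (lactonisation), or oligomerise, and the hydroquinone may be lost to air oxidation. The fallback gives up the four-membered ring and builds ring C onto a preformed ring A; it sets out from 5 and rejoins the route at 16. 1,2,3,5-Tetramethoxybenzene would be acylated with methoxyacetyl chloride and AlCl3 (CH2Cl2, 0 °C → rt; Friedel–Crafts acylation) to 2-methoxy-1-(2,3,4,6-tetramethoxyphenyl)ethan-1-one F1. The same Lewis acid should cleave the crowded methyl ether ortho to the ketone to give 1-(2-hydroxy-3,4,6-trimethoxyphenyl)-2-methoxyethan-1-one F2. O-Acylation of F2 with 5 (pyridine, rt) would give 2,3,5-trimethoxy-6-(2-methoxyacetyl)phenyl 2-methoxybenzoate F3. Baker–Venkataraman rearrangement (KOH, pyridine, 50 °C) would give 1-(2-hydroxy-3,4,6-trimethoxyphenyl)-2-methoxy-3-(2-methoxyphenyl)propane-1,3-dione F4, and cyclodehydration (H2SO4, AcOH, 60 °C) would give 16 directly.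

Step 4 (metalation and addition). Magnesiation may go in part to C5 under direction by carbonyl-bound magnesium, with ring opening of that anion; the metalated pyranone may add in Michael fashion to unmetalated 7; or the addition may take the vinylogous ester carbonyl. The fallback sets out from 7 and rejoins the route at 11. Zincation with the Lewis-acid-free amide TMPZnCl·LiCl (THF, 25 °C), which takes the position next to the ring oxygen in chromones, would give chloro[5-methoxy-6-(2-methoxyphenyl)-4-oxo-4H-pyran-2-yl]zinc F5. An iodine quench would give 6-iodo-3-methoxy-2-(2-methoxyphenyl)-4H-pyran-4-one F6 as an isolable compound of defined regiochemistry. Iodine–magnesium exchange with iPrMgCl·LiCl (THF, −78 °C) would then give 11 free of amine, ready for addition of 10 as in step 4.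

Step 2 (acylation and ring closure). The enolate may be acylated on oxygen or twice, or unenolised enaminone may be acylated at its α-carbon, so that too little of the C-acyl compound forms for cyclisation. The fallback sets out from 1 and rejoins the route at 6. Addition of 2-methoxyphenylmagnesium bromide to 1 (THF, 0 °C) would give 2-methoxy-1-(2-methoxyphenyl)ethan-1-one F7. Claisen condensation with ethyl acetate (NaH, THF, reflux) would give 2-methoxy-1-(2-methoxyphenyl)butane-1,3-dione F8. Condensation with N,N-dimethylformamide dimethyl acetal (toluene, 90 °C) can occur only at the acetyl methyl group, since the central carbon carries a single hydrogen, and would give 6, which is cyclised with CF3CO2H to 7 as in step 2.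

**Further compounds**
F1 | step 5 | 2-methoxy-1-(2,3,4,6-tetramethoxyphenyl)ethan-1-one | COCC(=O)c1c(OC)c(OC)c(OC)cc1OC
F2 | step 5 | 1-(2-hydroxy-3,4,6-trimethoxyphenyl)-2-methoxyethan-1-one | COCC(=O)c1c(O)c(OC)c(OC)cc1OC
F3 | step 5 | 2,3,5-trimethoxy-6-(2-methoxyacetyl)phenyl 2-methoxybenzoate | COCC(=O)c1c(OC(=O)c2ccccc2OC)c(OC)c(OC)cc1OC
F4 | step 5 | 1-(2-hydroxy-3,4,6-trimethoxyphenyl)-2-methoxy-3-(2-methoxyphenyl)propane-1,3-dione (racemic, keto form drawn) | COc1ccccc1C(=O)C(OC)C(=O)c1c(O)c(OC)c(OC)cc1OC
F5 | step 4 | chloro[5-methoxy-6-(2-methoxyphenyl)-4-oxo-4H-pyran-2-yl]zinc (LiCl complex) | COc1ccccc1-c1oc([Zn]Cl)cc(=O)c1OC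
F6 | step 4 | 6-iodo-3-methoxy-2-(2-methoxyphenyl)-4H-pyran-4-one | COc1ccccc1-c1oc(I)cc(=O)c1OC
F7 | step 2 | 2-methoxy-1-(2-methoxyphenyl)ethan-1-one | COCC(=O)c1ccccc1OC
F8 | step 2 | 2-methoxy-1-(2-methoxyphenyl)butane-1,3-dione (racemic, keto form drawn) | COc1ccccc1C(=O)C(OC)C(C)=O
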